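**Plan**

- Ring A (C1 bears the CH2CH2Ar chain, C2 and C4 the 4-hydroxybenzyl groups, C3 the OMe, C5 the OH, C6 is CH) has its two oxygens meta to each other with a carbon substituent between them. This is the 3-siloxyphenol pattern that a vinylketene and an ynol silyl ether assemble.
- Retrosynthesis: after removal of the O-methyl, silyl and benzyl groups, ring A is cut at C3–C4 and C5–C6 (and at C2–C3, which re-forms) into cyclobutenone 12 and siloxyalkyne 17.
- 12 is cut at its C3–CH2 bond (Grignard reagent from bromide 9) and across the four-membered ring (ketene from acid chloride 3 plus ethoxyacetylene 4); 17 is cut at the triple bond into ester 14 and CH2Br2.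
- Forward: three fragments (steps 1–3, 4–5, 7–8) are joined in step 6 (cyclobutenone) and step 9, where ring A, the only ring made, is closed. Methylation of O3, desilylation of O5 and hydrogenolysis complete the route.
- Stereochemistry: the target is achiral; the one stereocentre of 12 (C4, racemic) disappears when ring A aromatizes.

Key step: step 9

Remark on the chemistry: because the target has no stereocentre, 6, 11, 12, 19 and 21 are carried as racemates or diastereomer mixtures; their SMILES show one arbitrary enantiomer.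

**Route**

Step 1
Reactants: 1 3-(4-hydroxyphenyl)propanoic acid
Product: 2 3-(4-benzyloxyphenyl)propanoic acid
Conditions: BnBr, NaOH, EtOH/H2O, reflux; then HCl
Reagents that add atoms: benzyl bromide, BrCc1ccccc1
Why: Williamson etherification of the phenoxide, in which any benzyl ester formed is saponified by the excess hydroxide in the same pot, so acidification should give the ether acid.

Step 2
Reactants: 2 3-(4-benzyloxyphenyl)propanoic acid
Product: 3 3-(4-benzyloxyphenyl)propanoyl chloride
Conditions: (COCl)2, DMF (cat.), CH2Cl2, 0 °C → rt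
Reagents that add atoms: oxalyl chloride, ClC(=O)C(Cl)=O
Why: Acid chloride formation under Vilsmeier-type DMF catalysis, mild conditions that leave the benzyl aryl ether untouched.

Step 3
Reactants: 3 3-(4-benzyloxyphenyl)propanoyl chloride; 4 ethoxyacetylene
Product: 6 4-(4-benzyloxybenzyl)-3-ethoxycyclobut-2-en-1-one (racemic), via (4-benzyloxybenzyl)ketene 5 (not isolated)
Conditions: Et3N, 4 (3 equiv), Et2O, 0 °C → rt, slow addition of 3
Reagents that add atoms: none
Why: Dehydrochlorination gives the monosubstituted ketene 5, which should undergo the known regioselective ketene–alkoxyalkyne (2+2) cycloaddition (ketene carbonyl carbon to the unsubstituted alkyne carbon) to the 3-ethoxycyclobutenone, the C4 stereocentre forming as a racemate.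

Step 4
Reactants: 7 2-(3-hydroxyphenyl)ethanol
Product: 8 2-(3-benzyloxyphenyl)ethanol
Conditions: BnBr, K2CO3, acetone, reflux
Reagents that add atoms: benzyl bromide, BrCc1ccccc1
Why: Williamson etherification that is chemoselective for the phenol, since carbonate deprotonates the phenol but not the primary alcohol.

Step 5
Reactants: 8 2-(3-benzyloxyphenyl)ethanol
Product: 9 1-(benzyloxy)-3-(2-bromoethyl)benzene
Conditions: CBr4, PPh3, CH2Cl2, 0 °C → rt
Reagents that add atoms: carbon tetrabromide, BrC(Br)(Br)Br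
Why: Appel bromination of a primary alcohol under neutral conditions.

Step 6
Reactants: 9 1-(benzyloxy)-3-(2-bromoethyl)benzene; 6 4-(4-benzyloxybenzyl)-3-ethoxycyclobut-2-en-1-one
Product: 12 4-(4-benzyloxybenzyl)-3-[2-(3-benzyloxyphenyl)ethyl]cyclobut-2-en-1-one (racemic), via Grignard reagent 10 (not isolated), via cyclobutenol adduct 11 (not isolated)
Conditions: Mg, I2 (cat.), THF, rt; then 6, THF, −78 → 0 °C; then 1 M HCl, 0 °C → rt
Reagents that add atoms: water, O (the carbonyl oxygen of 12)
Why: Grignard 1,2-addition to the vinylogous ester followed by acid hydrolysis of the enol ether with loss of water (Stork–Danheiser-type 1,3-carbonyl transposition, the standard way from 3-ethoxycyclobutenones to 3-substituted cyclobutenones) should give 12, the carbinol centre being destroyed and C4 staying racemic.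

Step 7
Reactants: 13 ethyl (4-hydroxyphenyl)acetate
Product: 14 ethyl (4-benzyloxyphenyl)acetate
Conditions: BnBr, K2CO3, acetone, reflux
Reagents that add atoms: benzyl bromide, BrCc1ccccc1
Why: Williamson etherification of the phenol under conditions too weakly basic to alkylate the ester α-position.

Step 8
Reactants: 14 ethyl (4-benzyloxyphenyl)acetate
Product: 17 3-(4-benzyloxyphenyl)-1-(triisopropylsiloxy)prop-1-yne, via lithium dibromoenolate 15 (not isolated), via lithium ynolate 16 (not isolated)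
Conditions: CH2Br2, LiTMP (lithium 2,2,6,6-tetramethylpiperidide), THF, −78 °C; 14; LiN(SiMe3)2, −78 °C; n-BuLi, −78 → 0 °C; i-Pr3SiCl, −78 °C → rt
Reagents that add atoms: dibromomethane, BrCBr; chlorotriisopropylsilane, CC(C)[Si](Cl)(C(C)C)C(C)C
Why: Kowalski ester homologation, in which LiCHBr2 adds to the ester, enolate 15 undergoes bromine–lithium exchange and 1,2-shift of the arylmethyl group to ynolate 16, and the bulky chlorosilane silylates oxygen, as known for ynolate trapping to triisopropylsiloxyalkynes.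

Step 9
Reactants: 12 4-(4-benzyloxybenzyl)-3-[2-(3-benzyloxyphenyl)ethyl]cyclobut-2-en-1-one; 17 3-(4-benzyloxyphenyl)-1-(triisopropylsiloxy)prop-1-yne
Product: 22 2,6-bis(4-benzyloxybenzyl)-5-[2-(3-benzyloxyphenyl)ethyl]-3-(triisopropylsiloxy)phenol, via vinylketene 18 (not isolated), via vinylcyclobutenone 19 (not isolated), via dienylketene 20 (not isolated), via cyclohexadienone 21 (not isolated)
Conditions: 17 (1.3 equiv), toluene, 80 °C then 110 °C, argon
Reagents that add atoms: none
Why: Thermal 4π electrocyclic opening of 12 (cleavage of C1–C4, the C4 benzyl group turning outward) gives vinylketene 18, whose carbonyl carbon is attacked by the benzyl-bearing, nucleophilic carbon of ynol silyl ether 17 while the siloxy-bearing carbon bonds to the ketene α-carbon, so the (2+2) adduct 19 already holds the C3–C4 and C5–C6 bonds of ring A. A second 4π opening turns 19 into dienylketene 20, and ring A is closed by thermal disrotatory 6π electrocyclization between the ketene carbon and the benzyl-substituted diene terminus (re-forming C2–C3) to cyclohexadienone 21, which tautomerizes to phenol 22. The closest known reaction type is the Danheiser benzannulation of cyclobutenones with trialkylsiloxyalkynes to resorcinol monosilyl ethers. No stereocentre remains in 22, the transient ones of 12, 19 and 21 being lost on aromatization. The selectivity needed is regiochemical: the oxygen polarizes the alkyne so that only the carbon remote from oxygen adds to the ketene carbonyl, which places the siloxy group meta to the new hydroxyl with the benzylated carbon between them and delivers O3 free and O5 silylated. Both ring openings are reversible, so isomers that cannot cyclize should return to the productive pathway.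

Step 10
Reactants: 22 2,6-bis(4-benzyloxybenzyl)-5-[2-(3-benzyloxyphenyl)ethyl]-3-(triisopropylsiloxy)phenol
Product: 23 [2,4-bis(4-benzyloxybenzyl)-5-[2-(3-benzyloxyphenyl)ethyl]-3-methoxyphenoxy]triisopropylsilane
Conditions: MeI, K2CO3, acetone, 50 °C
Reagents that add atoms: iodomethane, CI
Why: Williamson O-methylation of the only free hydroxyl, all other oxygens being masked as silyl or benzyl ethers, so the methyl group can only go to O3.

Step 11
Reactants: 23 [2,4-bis(4-benzyloxybenzyl)-5-[2-(3-benzyloxyphenyl)ethyl]-3-methoxyphenoxy]triisopropylsilane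
Product: 24 2,4-bis(4-benzyloxybenzyl)-5-[2-(3-benzyloxyphenyl)ethyl]-3-methoxyphenol
Conditions: Bu4NF, THF, 0 °C; then H2O
Reagents that add atoms: none
Why: Fluoride-induced cleavage of the aryl silyl ether, driven by Si–F bond formation, which leaves methyl and benzyl ethers intact.

Step 12
Reactants: 24 2,4-bis(4-benzyloxybenzyl)-5-[2-(3-benzyloxyphenyl)ethyl]-3-methoxyphenol
Product: 25 bulbocodin C
Conditions: H2 (1 atm), Pd on carbon (10%), EtOAc/MeOH, rt
Reagents that add atoms: none
Why: Catalytic hydrogenolysis of the three benzyl aryl ethers, under which the diarylmethane and bibenzyl C–C bonds and the aryl methyl ether are inert.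

**Compound list**

1 | 3-(4-hydroxyphenyl)propanoic acid | OC(=O)CCc1ccc(O)cc1 | starting material
2 | 3-(4-benzyloxyphenyl)propanoic acid | OC(=O)CCc1ccc(OCc2ccccc2)cc1 | intermediate
3 | 3-(4-benzyloxyphenyl)propanoyl chloride | ClC(=O)CCc1ccc(OCc2ccccc2)cc1 | intermediate
4 | ethoxyacetylene | CCOC#C | starting material
5 | (4-benzyloxybenzyl)ketene, 3-(4-benzyloxyphenyl)prop-1-en-1-one (not isolated) | O=C=CCc1ccc(OCc2ccccc2)cc1 | intermediate
6 | 4-(4-benzyloxybenzyl)-3-ethoxycyclobut-2-en-1-one (racemic; one enantiomer drawn) | CCOC1=CC(=O)[C@@H]1Cc1ccc(OCc2ccccc2)cc1 | intermediate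
7 | 2-(3-hydroxyphenyl)ethanol | OCCc1cccc(O)c1 | starting material
8 | 2-(3-benzyloxyphenyl)ethanol | OCCc1cccc(OCc2ccccc2)c1 | intermediate
9 | 1-(benzyloxy)-3-(2-bromoethyl)benzene | BrCCc1cccc(OCc2ccccc2)c1 | intermediate
10 | [2-(3-benzyloxyphenyl)ethyl]magnesium bromide (not isolated) | Br[Mg]CCc1cccc(OCc2ccccc2)c1 | intermediate
11 | 1-[2-(3-benzyloxyphenyl)ethyl]-4-(4-benzyloxybenzyl)-3-ethoxycyclobut-2-en-1-ol (not isolated; bromomagnesium alkoxide until acid is added; diastereomer mixture, C1 unspecified) | CCOC1=CC(O)(CCc2cccc(OCc3ccccc3)c2)[C@@H]1Cc1ccc(OCc2ccccc2)cc1 | intermediate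
12 | 4-(4-benzyloxybenzyl)-3-[2-(3-benzyloxyphenyl)ethyl]cyclobut-2-en-1-one (racemic; one enantiomer drawn) | O=C1C=C(CCc2cccc(OCc3ccccc3)c2)[C@@H]1Cc1ccc(OCc2ccccc2)cc1 | intermediate
13 | ethyl (4-hydroxyphenyl)acetate | CCOC(=O)Cc1ccc(O)cc1 | starting material
14 | ethyl (4-benzyloxyphenyl)acetate | CCOC(=O)Cc1ccc(OCc2ccccc2)cc1 | intermediate
15 | lithium 3-(4-benzyloxyphenyl)-1,1-dibromoprop-1-en-2-olate (not isolated) | [Li+].[O-]C(Cc1ccc(OCc2ccccc2)cc1)=C(Br)Br | intermediate
16 | lithium 3-(4-benzyloxyphenyl)prop-1-yn-1-olate (not isolated) | [Li+].[O-]C#CCc1ccc(OCc2ccccc2)cc1 | intermediate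
17 | 3-(4-benzyloxyphenyl)-1-(triisopropylsiloxy)prop-1-yne | CC(C)[Si](OC#CCc1ccc(OCc2ccccc2)cc1)(C(C)C)C(C)C | intermediate
18 | (E)-5-(4-benzyloxyphenyl)-3-[2-(3-benzyloxyphenyl)ethyl]penta-1,3-dien-1-one (vinylketene, not isolated) | O=C=C/C(CCc1cccc(OCc2ccccc2)c1)=C/Cc1ccc(OCc2ccccc2)cc1 | intermediate
19 | 2-(4-benzyloxybenzyl)-4-[(E)-1-(3-benzyloxyphenyl)-5-(4-benzyloxyphenyl)pent-3-en-3-yl]-3-(triisopropylsiloxy)cyclobut-2-en-1-one (racemic, not isolated) | O=C1C(Cc2ccc(OCc3ccccc3)cc2)=C(O[Si](C(C)C)(C(C)C)C(C)C)[C@@H]1/C(CCc1cccc(OCc2ccccc2)c1)=C/Cc1ccc(OCc2ccccc2)cc1 | intermediate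
20 | (3E,5E)-2-(4-benzyloxybenzyl)-7-(4-benzyloxyphenyl)-5-[2-(3-benzyloxyphenyl)ethyl]-3-(triisopropylsiloxy)hepta-1,3,5-trien-1-one (dienylketene, not isolated) | O=C=C(Cc1ccc(OCc2ccccc2)cc1)/C(O[Si](C(C)C)(C(C)C)C(C)C)=C\C(CCc1cccc(OCc2ccccc2)c1)=C\Cc1ccc(OCc2ccccc2)cc1 | intermediate
21 | 2,6-bis(4-benzyloxybenzyl)-5-[2-(3-benzyloxyphenyl)ethyl]-3-(triisopropylsiloxy)cyclohexa-2,4-dien-1-one (racemic, not isolated) | O=C1C(Cc2ccc(OCc3ccccc3)cc2)=C(O[Si](C(C)C)(C(C)C)C(C)C)C=C(CCc2cccc(OCc3ccccc3)c2)[C@@H]1Cc1ccc(OCc2ccccc2)cc1 | intermediate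
22 | 2,6-bis(4-benzyloxybenzyl)-5-[2-(3-benzyloxyphenyl)ethyl]-3-(triisopropylsiloxy)phenol | Oc1c(Cc2ccc(OCc3ccccc3)cc2)c(O[Si](C(C)C)(C(C)C)C(C)C)cc(CCc2cccc(OCc3ccccc3)c2)c1Cc1ccc(OCc2ccccc2)cc1 | intermediate
23 | [2,4-bis(4-benzyloxybenzyl)-5-[2-(3-benzyloxyphenyl)ethyl]-3-methoxyphenoxy]triisopropylsilane | COc1c(Cc2ccc(OCc3ccccc3)cc2)c(O[Si](C(C)C)(C(C)C)C(C)C)cc(CCc2cccc(OCc3ccccc3)c2)c1Cc1ccc(OCc2ccccc2)cc1 | intermediate
24 | 2,4-bis(4-benzyloxybenzyl)-5-[2-(3-benzyloxyphenyl)ethyl]-3-methoxyphenol | COc1c(Cc2ccc(OCc3ccccc3)cc2)c(O)cc(CCc2cccc(OCc3ccccc3)c2)c1Cc1ccc(OCc2ccccc2)cc1 | intermediate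
25 | bulbocodin C, 2,4-bis(4-hydroxybenzyl)-5-[2-(3-hydroxyphenyl)ethyl]-3-methoxyphenol | COc1c(Cc2ccc(O)cc2)c(O)cc(CCc2cccc(O)c2)c1Cc1ccc(O)cc1 | target

**Count**

Total steps: 12. Longest linear sequence: 8 steps (1, 2, 3, 6, 9, 10, 11, 12).

**Steps most likely to fail**

Step 9. The C4 benzyl group may turn inward on ring opening, and the resulting (Z)-vinylketene could be drained by 1,5-hydrogen shift or self-condensation before the hindered siloxyalkyne adds. The fallback takes this substituent out of the annulation. It sets out from Grignard reagent 10 (made from 9 as in step 6) and siloxyalkyne 17 and comes back at 22. Addition of 10 to commercial 3-ethoxycyclobut-2-en-1-one (THF, −78 °C) would give the carbinol 1-[2-(3-benzyloxyphenyl)ethyl]-3-ethoxycyclobut-2-en-1-ol F1 (not isolated). Treatment with 1 M HCl should convert it into 3-[2-(3-benzyloxyphenyl)ethyl]cyclobut-2-en-1-one F2, a cyclobutenone without a C4 substituent. Heating F2 with 17 (toluene, 80 °C) should give, by the same ketene cascade, 2-(4-benzyloxybenzyl)-5-[2-(3-benzyloxyphenyl)ethyl]-3-(triisopropylsiloxy)phenol F3, in which C6 is the only free position ortho to the hydroxyl. Boron-templated ortho-hydroxybenzylation with 4-benzyloxybenzaldehyde and PhB(OH)2 (EtCO2H cat., toluene, reflux, water removal) would give 8-(4-benzyloxybenzyl)-4-(4-benzyloxyphenyl)-5-[2-(3-benzyloxyphenyl)ethyl]-2-phenyl-7-(triisopropylsiloxy)-4H-1,3,2-benzodioxaborinine F4. Ionic hydrogenation (Et3SiH, CF3CO2H, CH2Cl2, 0 °C) should then cleave the doubly benzylic C–O bond and give 22.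

Step 8. LiCHBr2 or LiTMP may deprotonate the acidic benzylic α-position of the arylacetate instead of adding to the carbonyl, and the propargylic benzylic CH2 of the ynolate may isomerize under the basic conditions. The fallback reaches the ynolate by oxidation of an acetylide. It sets out from 14 and comes back at ynolate 16 (and from there 17). Reduction of 14 with i-Bu2AlH (CH2Cl2, −78 °C) would give (4-benzyloxyphenyl)acetaldehyde F5. Corey–Fuchs olefination (CBr4, PPh3, CH2Cl2, 0 °C) would give 1-(benzyloxy)-4-(3,3-dibromoprop-2-en-1-yl)benzene F6. Two equivalents of n-BuLi (THF, −78 °C) should give, by Fritsch–Buttenberg–Wiechell rearrangement, [3-(4-benzyloxyphenyl)prop-1-yn-1-yl]lithium F7 (not isolated). Oxidation of F7 with LiOO-t-Bu (from t-BuOOH and LiN(SiMe3)2, −78 → 0 °C) is a known way from lithium acetylides to ynolates and should give 16, which is silylated with i-Pr3SiCl as in step 8.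

Step 3. Dimerization of the monosubstituted ketene and its acylation by unreacted acid chloride may outrun the (2+2) addition to ethoxyacetylene. The fallback builds the four-membered ring by keteniminium–alkyne (2+2) cycloaddition and also replaces step 6. It sets out from acid chloride 3 and bromide 9 and comes back at 12.
- Acid chloride 3 with Me2NH (THF, 0 °C) would give N,N-dimethyl-3-(4-benzyloxyphenyl)propanamide F8.
- Bromide 9 with LiC≡CH·H2NCH2CH2NH2 (DMSO, rt) would give 1-(benzyloxy)-3-(but-3-yn-1-yl)benzene F9.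
- Activation of F8 with Tf2O and 2,4,6-collidine (ClCH2CH2Cl, reflux) should give the keteniminium salt N-[3-(4-benzyloxyphenyl)prop-1-en-1-ylidene]-N-methylmethanaminium triflate F10 (not isolated).
- F10 should add to the terminal alkyne F9, iminium carbon to the CH terminus, to give N-{4-(4-benzyloxybenzyl)-3-[2-(3-benzyloxyphenyl)ethyl]cyclobut-2-en-1-ylidene}-N-methylmethanaminium triflate F11 (not isolated).
- Hydrolysis of F11 with aqueous NaHCO3 would deliver 12.

**Further compounds**

F1 | step 9 | 1-[2-(3-benzyloxyphenyl)ethyl]-3-ethoxycyclobut-2-en-1-ol | CCOC1=CC(O)(CCc2cccc(OCc3ccccc3)c2)C1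
F2 | step 9 | 3-[2-(3-benzyloxyphenyl)ethyl]cyclobut-2-en-1-one | O=C1C=C(CCc2cccc(OCc3ccccc3)c2)C1
F3 | step 9 | 2-(4-benzyloxybenzyl)-5-[2-(3-benzyloxyphenyl)ethyl]-3-(triisopropylsiloxy)phenol | Oc1cc(CCc2cccc(OCc3ccccc3)c2)cc(O[Si](C(C)C)(C(C)C)C(C)C)c1Cc1ccc(OCc2ccccc2)cc1
F4 | step 9 | 8-(4-benzyloxybenzyl)-4-(4-benzyloxyphenyl)-5-[2-(3-benzyloxyphenyl)ethyl]-2-phenyl-7-(triisopropylsiloxy)-4H-1,3,2-benzodioxaborinine (racemic) | c1ccccc1B1Oc2c(Cc3ccc(OCc4ccccc4)cc3)c(O[Si](C(C)C)(C(C)C)C(C)C)cc(CCc3cccc(OCc4ccccc4)c3)c2C(c2ccc(OCc3ccccc3)cc2)O1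
F5 | step 8 | (4-benzyloxyphenyl)acetaldehyde | O=CCc1ccc(OCc2ccccc2)cc1
F6 | step 8 | 1-(benzyloxy)-4-(3,3-dibromoprop-2-en-1-yl)benzene | BrC(Br)=CCc1ccc(OCc2ccccc2)cc1
F7 | step 8 | [3-(4-benzyloxyphenyl)prop-1-yn-1-yl]lithium | [Li]C#CCc1ccc(OCc2ccccc2)cc1
F8 | step 3 | N,N-dimethyl-3-(4-benzyloxyphenyl)propanamide | CN(C)C(=O)CCc1ccc(OCc2ccccc2)cc1
F9 | step 3 | 1-(benzyloxy)-3-(but-3-yn-1-yl)benzene | C#CCCc1cccc(OCc2ccccc2)c1
F10 | step 3 | N-[3-(4-benzyloxyphenyl)prop-1-en-1-ylidene]-N-methylmethanaminium triflate | C[N+](C)=C=CCc1ccc(OCc2ccccc2)cc1.[O-]S(=O)(=O)C(F)(F)F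
F11 | step 3 | N-{4-(4-benzyloxybenzyl)-3-[2-(3-benzyloxyphenyl)ethyl]cyclobut-2-en-1-ylidene}-N-methylmethanaminium triflate (racemic) | C[N+](C)=C1C=C(CCc2cccc(OCc3ccccc3)c2)C1Cc1ccc(OCc2ccccc2)cc1.[O-]S(=O)(=O)C(F)(F)F
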